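## Retrosynthetic overview

1. Feature: in the naphthalene half, ring C1'–C2'–C3'–C4'–C4a'–C8a' carries ring A (through C5) at C1', directly across from the oxygen on C4'. C2' holds a one-carbon group and C3' only H. This is the pattern left when a C1'–O–C4' bridge is broken at its aryl-bearing carbon, with C2'/C3' supplied by an alkyne.
2. Nitrogen ring (formed last): C1–C8a by Bischler–Napieralski closure of the (S)-acetamide. The 2'-CH3 traces back to 2'-CO2Me, and the amine travels as its N,N-dibenzyl derivative.
3. Naphthalene ring (key): C1'–C2' and C3'–C4' come from the Diels–Alder reaction of a transient 1-aryl-4-methoxyisobenzofuran with methyl propiolate. The bridge opens in the same flask to the 4'-naphthol.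
4. C5–C1' is made earlier by adding the ring A aryllithium to the carbonyl of 4-methoxyphthalide, whose substitution fixes 5'-OMe. C3 (S) comes from the L-alaninol series by Grignard opening of an aziridine.
5. Ring order: phthalide lactone, transient furan ring, naphthalene ring C1'–C4', dihydropyridine ring.

Key step: step 10

Assumption: the SMILES fixes only C3 (S) and leaves the configurationally stable C5–C1' axis open; the route does not control this axis, so both atropo-diastereomers arise in step 10, travel together and are separated after step 16, the one with the ancistrocladine-type axis being the natural product.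

## Route

Step 1
Reactants: 1 3-methoxy-2-methylbenzoic acid
Product: 2 methyl 3-methoxy-2-methylbenzoate
Conditions: MeOH, H2SO4 (cat.), reflux
Reagents that add atoms: methanol (CO)
Why: Fischer esterification in excess methanol should be clean and removes the acidic proton before the radical step.

Step 2
Reactants: 2 methyl 3-methoxy-2-methylbenzoate
Product: 3 methyl 2-(bromomethyl)-3-methoxybenzoate
Conditions: NBS (1.05 equiv), AIBN (cat.), PhCF3, reflux
Reagents that add atoms: N-bromosuccinimide (O=C1CCC(=O)N1Br)
Why: Wohl–Ziegler bromination, in which the 2-methyl group holds the only benzylic C–H bonds and radical conditions in a non-polar solvent with about one equivalent of NBS should hold back ionic bromination of the anisole ring.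

Step 3
Reactants: 3 methyl 2-(bromomethyl)-3-methoxybenzoate
Product: 4 4-methoxyphthalide (4-methoxy-2-benzofuran-1(3H)-one)
Conditions: CaCO3, dioxane–H2O (1:1), reflux
Reagents that add atoms: water (O)
Why: Hydrolysis of the benzylic bromide and spontaneous five-membered lactonisation onto the neighbouring methyl ester (nucleophilic acyl substitution) should give the phthalide, in which the methoxy group is locked next to the OCH2 carbon.

Step 4
Reactants: 5 N-Boc-L-alaninol (tert-butyl [(S)-1-hydroxypropan-2-yl]carbamate)
Product: 7 tert-butyl (S)-2-methylaziridine-1-carboxylate, via O-tosylate 6 (not isolated)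
Conditions: TsCl, KOH (powdered), THF, 0 °C to reflux
Reagents that add atoms: none
Why: O-sulfonylation followed by base-induced intramolecular SN2 displacement (3-exo-tet) by the carbamate nitrogen at the primary carbon closes the aziridine, and since no bond to the stereocentre is broken the S configuration is carried over.

Step 5
Reactants: 8 1-bromo-3,5-dimethoxybenzene; 7 tert-butyl (S)-2-methylaziridine-1-carboxylate
Product: 10 tert-butyl [(S)-1-(3,5-dimethoxyphenyl)propan-2-yl]carbamate, via 3,5-dimethoxyphenylmagnesium bromide 9 (not isolated)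
Conditions: 8, Mg, THF, reflux; then CuBr·SMe2 (10 mol %), 7, THF, −30 °C to rt; H2O
Reagents that add atoms: none
Why: Copper-catalysed Grignard opening of an N-acyl-activated aziridine is an SN2 attack at the unsubstituted CH2, so the C4–aryl bond forms while the stereocentre (future C3, S) is left untouched.

Step 6
Reactants: 10 tert-butyl [(S)-1-(3,5-dimethoxyphenyl)propan-2-yl]carbamate
Product: 11 tert-butyl [(S)-1-(2-bromo-3,5-dimethoxyphenyl)propan-2-yl]carbamate
Conditions: NBS (1.0 equiv), MeCN, −10 to 0 °C
Reagents that add atoms: N-bromosuccinimide (O=C1CCC(=O)N1Br)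
Why: Electrophilic aromatic bromination of a 5-alkylresorcinol dimethyl ether goes para to one methoxy group, at either of the two equivalent carbons next to the side chain rather than at the crowded carbon between both methoxy groups, and it is placed at the carbamate stage because NBS would oxidise a benzylic tertiary amine.

Step 7
Reactants: 11 tert-butyl [(S)-1-(2-bromo-3,5-dimethoxyphenyl)propan-2-yl]carbamate
Product: 12 (S)-1-(2-bromo-3,5-dimethoxyphenyl)propan-2-amine
Conditions: HCl (4 M in dioxane), rt; aq NaOH
Reagents that add atoms: none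
Why: Acidolysis of the tert-butyl carbamate (loss of the tert-butyl cation, then decarboxylation) should be clean, with chloride and dioxane limiting tert-butylation of the electron-rich ring.

Step 8
Reactants: 12 (S)-1-(2-bromo-3,5-dimethoxyphenyl)propan-2-amine
Product: 13 (S)-N,N-dibenzyl-1-(2-bromo-3,5-dimethoxyphenyl)propan-2-amine
Conditions: BnBr (2.3 equiv), K2CO3, MeCN, 70 °C
Reagents that add atoms: benzyl bromide (BrCc1ccccc1)
Why: Twofold SN2 N-alkylation gives a tertiary amine without N–H, which tolerates the organolithium step, cannot condense with the later ketone to a six-membered cyclic imine, and is removable by hydrogenolysis.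

Step 9
Reactants: 13 (S)-N,N-dibenzyl-1-(2-bromo-3,5-dimethoxyphenyl)propan-2-amine; 4 4-methoxyphthalide
Product: 15 (S)-{2-[2-(dibenzylamino)propyl]-4,6-dimethoxyphenyl}[2-(hydroxymethyl)-3-methoxyphenyl]methanone, via ring A aryllithium 14 (not isolated)
Conditions: n-BuLi (1.05 equiv), THF, −78 °C; cannulated into 4, THF, −78 to −20 °C; H2O; short filtration over Et3N-deactivated silica
Reagents that add atoms: none
Why: Bromine–lithium exchange followed by single nucleophilic addition of the aryl metal to the lactone carbonyl, a known way to open phthalides, forms C5–C1', and the lithium lactolate and the doubly ortho-substituted ketone behind it should resist a second addition.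

Step 10
Reactants: 15 (S)-{2-[2-(dibenzylamino)propyl]-4,6-dimethoxyphenyl}[2-(hydroxymethyl)-3-methoxyphenyl]methanone; 16 methyl propiolate
Product: 20 methyl 1-{2-[(S)-2-(dibenzylamino)propyl]-4,6-dimethoxyphenyl}-4-hydroxy-5-methoxy-2-naphthoate, via lactol tautomer 17 (not isolated), via 1-arylisobenzofuran 18 (not isolated), via oxa-bridged cycloadduct 19 (not isolated)
Conditions: CF3CO2H (2.5 equiv), ClCH2CH2Cl, rt, Ar; then 16 (5 equiv), 60 °C; aq NaHCO3
Reagents that add atoms: none
Why: With the amine first parked as its ammonium salt (so that it cannot trigger base-catalysed addition of the alcohol to the propiolate), acid ionises lactol 17 to an aryl-stabilised oxocarbenium ion that loses a proton from its OCH2 group to give the o-quinoid furan 18, which adds the alkyne in a concerted but asynchronous suprafacial (4+2) cycloaddition driven by recovery of the benzene sextet. The closest known reaction type is the trapping of 1-arylisobenzofurans by acetylenic esters with acid opening to 1-aryl-4-hydroxynaphthoates, the standard entry to arylnaphthalene lignans. The one ring closed, C1'–C2'–C3'–C4'–C4a'–C8a', is formed intermolecularly with C1'–C2' and C3'–C4' made in the same event, after which acid breaks the C1'–O bond of 19 (doubly benzylic cation carrying the dimethoxyaryl ring, whereas C4'–O ionisation leads nowhere because C1' has no hydrogen to lose) and loss of H-4' leaves the oxygen on C4' as the naphthol. The two bridgehead stereocentres of 19 are erased on aromatisation, C3 in the side chain is a spectator, and the hindered C5–C1' axis appears without control, so 20 is expected as two atropo-diastereomers. The selectivity needed is the orientation of the propiolate (ester on C2', not C3'): the electrophilic alkyne CH should begin bonding at the open, hydrogen-bearing furan carbon (future C4') because the developing positive charge then rests on the carbon flanked by the furan oxygen and the 2,4-dimethoxyaryl ring, the late-forming bond tolerates the crowded terminus (the ortho rule of 1-substituted dienes), and the nearby ammonium N–H may help by hydrogen bonding to the ester carbonyl. The methoxy group peri to C4' donates towards the other terminus and ring A is bulky, so this orientation is the real uncertainty of the route, although the unwanted 3'-ester would be a chelated salicylate-type naphthol that should be easy to recognise and remove by chromatography.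

Step 11
Reactants: 20 methyl 1-{2-[(S)-2-(dibenzylamino)propyl]-4,6-dimethoxyphenyl}-4-hydroxy-5-methoxy-2-naphthoate
Product: 21 methyl 1-{2-[(S)-2-(dibenzylamino)propyl]-4,6-dimethoxyphenyl}-4,5-dimethoxy-2-naphthoate
Conditions: MeI (1.2 equiv), K2CO3, DMF, rt
Reagents that add atoms: iodomethane (CI)
Why: Williamson O-methylation, in which the naphtholate should consume the small excess of MeI far faster than the hindered, α-branched dibenzylamine, so quaternisation is not expected to compete.

Step 12
Reactants: 21 methyl 1-{2-[(S)-2-(dibenzylamino)propyl]-4,6-dimethoxyphenyl}-4,5-dimethoxy-2-naphthoate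
Product: 22 (1-{2-[(S)-2-(dibenzylamino)propyl]-4,6-dimethoxyphenyl}-4,5-dimethoxynaphthalen-2-yl)methanol
Conditions: LiAlH4, THF, 0 °C to reflux; H2O, aq NaOH
Reagents that add atoms: none
Why: Hydride reduction of the ester with LiAlH4 should reach the primary alcohol even next to the bulky ring A, while aryl ethers and benzylamines are inert.

Step 13
Reactants: 22 (1-{2-[(S)-2-(dibenzylamino)propyl]-4,6-dimethoxyphenyl}-4,5-dimethoxynaphthalen-2-yl)methanol
Product: 23 (1-{2-[(S)-2-(dibenzylamino)propyl]-4,6-dimethoxyphenyl}-4,5-dimethoxynaphthalen-2-yl)methyl acetate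
Conditions: Ac2O, pyridine, DMAP (cat.), CH2Cl2, rt
Reagents that add atoms: acetic anhydride (CC(=O)OC(C)=O)
Why: DMAP-catalysed O-acetylation turns the hydroxyl into a better leaving group for the coming hydrogenolysis, and the tertiary amine cannot be acylated.

Step 14
Reactants: 23 (1-{2-[(S)-2-(dibenzylamino)propyl]-4,6-dimethoxyphenyl}-4,5-dimethoxynaphthalen-2-yl)methyl acetate
Product: 24 (S)-1-[2-(4,5-dimethoxy-2-methylnaphthalen-1-yl)-3,5-dimethoxyphenyl]propan-2-amine
Conditions: H2 (4 bar), Pd(OH)2/C, EtOH–AcOH (10:1), rt; aq NaOH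
Reagents that add atoms: none
Why: Heterogeneous catalytic hydrogenolysis should cleave in one operation the 2-naphthylmethyl C–O bond and both benzylic C–N bonds, the acetic acid keeping the liberated amine protonated so that it neither poisons the catalyst nor picks up the O-acetyl group.

Step 15
Reactants: 24 (S)-1-[2-(4,5-dimethoxy-2-methylnaphthalen-1-yl)-3,5-dimethoxyphenyl]propan-2-amine
Product: 25 N-{(S)-1-[2-(4,5-dimethoxy-2-methylnaphthalen-1-yl)-3,5-dimethoxyphenyl]propan-2-yl}acetamide
Conditions: Ac2O, Et3N, CH2Cl2, 0 °C to rt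
Reagents that add atoms: acetic anhydride (CC(=O)OC(C)=O)
Why: N-acylation of the only nucleophilic group, a primary amine, by an anhydride brings in C1 and its methyl group.

Step 16
Reactants: 25 N-{(S)-1-[2-(4,5-dimethoxy-2-methylnaphthalen-1-yl)-3,5-dimethoxyphenyl]propan-2-yl}acetamide
Product: 26 O-methylancistrocladinine
Conditions: POCl3, MeCN, reflux; aq NaOH; separation of the two atropo-diastereomers by chromatography or crystallisation
Reagents that add atoms: none
Why: Bischler–Napieralski cyclodehydration, in which the activated amide attacks the only free position ortho to the side chain (C8a, ortho to 8-OMe and para to 6-OMe) in a 6-endo-dig closure, C3 is not involved and stays S, and the two axial isomers are diastereomers and thus separable by ordinary means.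

## Compound list

1 | 3-methoxy-2-methylbenzoic acid | COc1cccc(C(=O)O)c1C | starting material
2 | methyl 3-methoxy-2-methylbenzoate | COC(=O)c1cccc(OC)c1C | intermediate
3 | methyl 2-(bromomethyl)-3-methoxybenzoate | COC(=O)c1cccc(OC)c1CBr | intermediate
4 | 4-methoxyphthalide | COc1cccc2C(=O)OCc12 | intermediate
5 | N-Boc-L-alaninol, tert-butyl [(S)-1-hydroxypropan-2-yl]carbamate | C[C@H](NC(=O)OC(C)(C)C)CO | starting material
6 | (S)-2-[(tert-butoxycarbonyl)amino]propyl 4-methylbenzenesulfonate | C[C@H](NC(=O)OC(C)(C)C)COS(=O)(=O)c1ccc(C)cc1 | intermediate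
7 | tert-butyl (S)-2-methylaziridine-1-carboxylate | C[C@H]1CN1C(=O)OC(C)(C)C | intermediate
8 | 1-bromo-3,5-dimethoxybenzene | COc1cc(Br)cc(OC)c1 | starting material
9 | 3,5-dimethoxyphenylmagnesium bromide | COc1cc([Mg]Br)cc(OC)c1 | intermediate
10 | tert-butyl [(S)-1-(3,5-dimethoxyphenyl)propan-2-yl]carbamate | C[C@H](NC(=O)OC(C)(C)C)Cc1cc(OC)cc(OC)c1 | intermediate
11 | tert-butyl [(S)-1-(2-bromo-3,5-dimethoxyphenyl)propan-2-yl]carbamate | C[C@H](NC(=O)OC(C)(C)C)Cc1cc(OC)cc(OC)c1Br | intermediate
12 | (S)-1-(2-bromo-3,5-dimethoxyphenyl)propan-2-amine | C[C@H](N)Cc1cc(OC)cc(OC)c1Br | intermediate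
13 | (S)-N,N-dibenzyl-1-(2-bromo-3,5-dimethoxyphenyl)propan-2-amine | COc1cc(OC)c(Br)c(C[C@H](C)N(Cc2ccccc2)Cc2ccccc2)c1 | intermediate
14 | {2-[(S)-2-(dibenzylamino)propyl]-4,6-dimethoxyphenyl}lithium | COc1cc(OC)c([Li])c(C[C@H](C)N(Cc2ccccc2)Cc2ccccc2)c1 | intermediate
15 | (S)-{2-[2-(dibenzylamino)propyl]-4,6-dimethoxyphenyl}[2-(hydroxymethyl)-3-methoxyphenyl]methanone (keto alcohol, in equilibrium with 17) | OCc1c(OC)cccc1C(=O)c1c(OC)cc(OC)cc1C[C@H](C)N(Cc1ccccc1)Cc1ccccc1 | intermediate
16 | methyl propiolate | C#CC(=O)OC | starting material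
17 | 1-{2-[(S)-2-(dibenzylamino)propyl]-4,6-dimethoxyphenyl}-4-methoxy-1,3-dihydro-2-benzofuran-1-ol (lactol, both epimers at C1) | COc1cccc2c1COC2(O)c1c(OC)cc(OC)cc1C[C@H](C)N(Cc1ccccc1)Cc1ccccc1 | intermediate
18 | 1-{2-[(S)-2-(dibenzylamino)propyl]-4,6-dimethoxyphenyl}-4-methoxy-2-benzofuran (isobenzofuran) | COc1cccc2c(-c3c(OC)cc(OC)cc3C[C@H](C)N(Cc3ccccc3)Cc3ccccc3)occ12 | intermediate
19 | methyl 1-{2-[(S)-2-(dibenzylamino)propyl]-4,6-dimethoxyphenyl}-5-methoxy-1,4-dihydro-1,4-epoxynaphthalene-2-carboxylate (bridgeheads not controlled) | COC(=O)C1=CC2OC1(c1c(OC)cc(OC)cc1C[C@H](C)N(Cc1ccccc1)Cc1ccccc1)c1cccc(OC)c12 | intermediate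
20 | methyl 1-{2-[(S)-2-(dibenzylamino)propyl]-4,6-dimethoxyphenyl}-4-hydroxy-5-methoxy-2-naphthoate | COC(=O)c1cc(O)c2c(OC)cccc2c1-c1c(OC)cc(OC)cc1C[C@H](C)N(Cc1ccccc1)Cc1ccccc1 | intermediate
21 | methyl 1-{2-[(S)-2-(dibenzylamino)propyl]-4,6-dimethoxyphenyl}-4,5-dimethoxy-2-naphthoate | COC(=O)c1cc(OC)c2c(OC)cccc2c1-c1c(OC)cc(OC)cc1C[C@H](C)N(Cc1ccccc1)Cc1ccccc1 | intermediate
22 | (1-{2-[(S)-2-(dibenzylamino)propyl]-4,6-dimethoxyphenyl}-4,5-dimethoxynaphthalen-2-yl)methanol | OCc1cc(OC)c2c(OC)cccc2c1-c1c(OC)cc(OC)cc1C[C@H](C)N(Cc1ccccc1)Cc1ccccc1 | intermediate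
23 | (1-{2-[(S)-2-(dibenzylamino)propyl]-4,6-dimethoxyphenyl}-4,5-dimethoxynaphthalen-2-yl)methyl acetate | CC(=O)OCc1cc(OC)c2c(OC)cccc2c1-c1c(OC)cc(OC)cc1C[C@H](C)N(Cc1ccccc1)Cc1ccccc1 | intermediate
24 | (S)-1-[2-(4,5-dimethoxy-2-methylnaphthalen-1-yl)-3,5-dimethoxyphenyl]propan-2-amine | Cc1cc(OC)c2c(OC)cccc2c1-c1c(OC)cc(OC)cc1C[C@H](C)N | intermediate
25 | N-{(S)-1-[2-(4,5-dimethoxy-2-methylnaphthalen-1-yl)-3,5-dimethoxyphenyl]propan-2-yl}acetamide | Cc1cc(OC)c2c(OC)cccc2c1-c1c(OC)cc(OC)cc1C[C@H](C)NC(C)=O | intermediate
26 | O-methylancistrocladinine, (3S)-5-(4,5-dimethoxy-2-methylnaphthalen-1-yl)-6,8-dimethoxy-1,3-dimethyl-3,4-dihydroisoquinoline | COc1cc(OC)c(-c2c(C)cc(OC)c3c(OC)cccc23)c2c1C(C)=N[C@@H](C)C2 | target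

## Step count and risks

Total step count: 16.
Longest linear sequence: 13 steps (steps 4 to 16, starting from 5).

**1. Step 10.** The propiolate may add in the reverse orientation, since the peri methoxy group and the bulk of ring A both push that way. The isobenzofuran may also oligomerise under acid before the only moderately reactive dienophile traps it.

The fallback sets out from 15 and comes back at 20.
- 15 is treated under the same acid conditions with the symmetrical and more reactive dimethyl acetylenedicarboxylate, so orientation no longer matters. This gives dimethyl 1-{2-[(S)-2-(dibenzylamino)propyl]-4,6-dimethoxyphenyl}-4-hydroxy-5-methoxynaphthalene-2,3-dicarboxylate F1.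
- KOH in aqueous MeOH should saponify only the 3'-ester, because the 2'-ester is screened by the perpendicular ring A. This gives 4-{2-[(S)-2-(dibenzylamino)propyl]-4,6-dimethoxyphenyl}-1-hydroxy-8-methoxy-3-(methoxycarbonyl)-2-naphthoic acid F2.
- As a 1-hydroxy-2-naphthoic acid, F2 should lose CO2 through its keto tautomer on heating in DMSO at about 140 °C, which delivers 20.

**2. Step 9.** The hindered, strongly basic aryllithium may abstract a proton from the OCH2 group of the phthalide in place of adding to the carbonyl, or a second addition may occur.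

The fallback sets out from 13 and comes back at isobenzofuran 18 inside step 10, and so at 20.
- Bromine–lithium exchange on 13 and quenching with DMF gives 2-[(S)-2-(dibenzylamino)propyl]-4,6-dimethoxybenzaldehyde F3.
- Separately, commercial 2-bromo-6-methoxybenzaldehyde is converted with HC(OMe)3 and TsOH in MeOH into 1-bromo-2-(dimethoxymethyl)-3-methoxybenzene F4.
- F4 is lithiated with n-BuLi at −78 °C and added to F3 to give {2-[(S)-2-(dibenzylamino)propyl]-4,6-dimethoxyphenyl}[2-(dimethoxymethyl)-3-methoxyphenyl]methanol F5.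
- Under the acid conditions of step 10, F5 should cyclise and lose two molecules of methanol to give the same 18. This is the hydroxy acetal route to isobenzofurans.

**3. Step 14.** C–O hydrogenolysis at the shielded 2'-CH2OAc group may stay incomplete while N-debenzylation goes ahead, after which the acetyl group could migrate from oxygen to nitrogen.

The fallback sets out from 22 and comes back at 24.
- An Appel reaction (CBr4, PPh3, CH2Cl2, 0 °C) gives (S)-N,N-dibenzyl-1-{2-[2-(bromomethyl)-4,5-dimethoxynaphthalen-1-yl]-3,5-dimethoxyphenyl}propan-2-amine F6.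
- F6 is used at once and reduced by SN2 hydride delivery with LiBHEt3 in THF to (S)-N,N-dibenzyl-1-[2-(4,5-dimethoxy-2-methylnaphthalen-1-yl)-3,5-dimethoxyphenyl]propan-2-amine F7.
- Hydrogenolysis over Pd(OH)2/C then has to remove only the two N-benzyl groups to reach 24.

## Further compounds

F1 | step 10 | dimethyl 1-{2-[(S)-2-(dibenzylamino)propyl]-4,6-dimethoxyphenyl}-4-hydroxy-5-methoxynaphthalene-2,3-dicarboxylate | COC(=O)c1c(O)c2c(OC)cccc2c(-c2c(OC)cc(OC)cc2C[C@H](C)N(Cc2ccccc2)Cc2ccccc2)c1C(=O)OC
F2 | step 10 | 4-{2-[(S)-2-(dibenzylamino)propyl]-4,6-dimethoxyphenyl}-1-hydroxy-8-methoxy-3-(methoxycarbonyl)-2-naphthoic acid | OC(=O)c1c(O)c2c(OC)cccc2c(-c2c(OC)cc(OC)cc2C[C@H](C)N(Cc2ccccc2)Cc2ccccc2)c1C(=O)OC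
F3 | step 9 | 2-[(S)-2-(dibenzylamino)propyl]-4,6-dimethoxybenzaldehyde | O=Cc1c(OC)cc(OC)cc1C[C@H](C)N(Cc1ccccc1)Cc1ccccc1
F4 | step 9 | 1-bromo-2-(dimethoxymethyl)-3-methoxybenzene | COC(OC)c1c(Br)cccc1OC
F5 | step 9 | {2-[(S)-2-(dibenzylamino)propyl]-4,6-dimethoxyphenyl}[2-(dimethoxymethyl)-3-methoxyphenyl]methanol (both carbinol epimers) | COC(OC)c1c(OC)cccc1C(O)c1c(OC)cc(OC)cc1C[C@H](C)N(Cc1ccccc1)Cc1ccccc1
F6 | step 14 | (S)-N,N-dibenzyl-1-{2-[2-(bromomethyl)-4,5-dimethoxynaphthalen-1-yl]-3,5-dimethoxyphenyl}propan-2-amine | BrCc1cc(OC)c2c(OC)cccc2c1-c1c(OC)cc(OC)cc1C[C@H](C)N(Cc1ccccc1)Cc1ccccc1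
F7 | step 14 | (S)-N,N-dibenzyl-1-[2-(4,5-dimethoxy-2-methylnaphthalen-1-yl)-3,5-dimethoxyphenyl]propan-2-amine | Cc1cc(OC)c2c(OC)cccc2c1-c1c(OC)cc(OC)cc1C[C@H](C)N(Cc1ccccc1)Cc1ccccc1
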